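**Retrosynthetic overview**
- The aryl acetate is made last by Baeyer–Villiger oxidation of 2,4-dihydroxy-6-pentadecylacetophenone, so the acetate sits by construction on the oxygen flanked by the chain and a hydroxyl.
- That ketone comes from 1,3-dimethoxy-5-pentadecylbenzene by Friedel–Crafts acetylation and O-demethylation in one flask.
- Key C–C bond (ArCH2–C14): the aldehyde carbon of 3,5-dimethoxybenzaldehyde is used as a carbanion through its N–H hydrazone and coupled with 1-bromotetradecane under nickel catalysis with loss of N2. Two electrophilic carbons are joined and the carbonyl oxygen is removed in the same operation.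
- Rings: the only ring (benzene) is bought with the aldehyde; no ring is formed.

Assumption: the target has no stereocentre and no stereogenic double bond, so the "single enantiomer" is the one achiral structure drawn and nothing has to be set or preserved.

**Route**

Step 1
Reactants: 1 3,5-dimethoxybenzaldehyde; 2 hydrazine monohydrate; 3 1-bromotetradecane
Product: 5 1,3-dimethoxy-5-pentadecylbenzene, via hydrazone 4 (not isolated)
Conditions: 2 (1.2 equiv), THF, rt, 1 h, Na2SO4; then 3, Ni(cod)2 (10 mol%), 4,4'-di-tert-butyl-2,2'-bipyridine (12 mol%), K3PO4 (2 equiv), 4 Å MS, THF, 60 °C, 16 h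
Reagents that add atoms: none
Why: Nickel-catalysed denitrogenative alkylation of an N–H hydrazone (Wolff–Kishner-type carbanion coupling): the deprotonated hydrazone makes the former carbonyl carbon nucleophilic, zerovalent nickel/bipyridine activates the primary bromide, the C–C bond forms to C1 of the tetradecyl group and the resulting diazene loses N2 to leave the benzylic CH2; no stereocentre is formed.

Step 2
Reactants: 5 1,3-dimethoxy-5-pentadecylbenzene
Product: 7 1-(2,4-dihydroxy-6-pentadecylphenyl)ethan-1-one, via dimethoxy ketone 6 (not isolated)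
Conditions: AcCl (1.1 equiv), AlCl3 (1.2 equiv), CH2Cl2, 0 °C, 1 h; then BBr3 (4 equiv), −78 °C → rt, 12 h; ice-water
Reagents that add atoms: acetyl chloride, CC(Cl)=O
Why: Friedel–Crafts acylation followed in the same flask by Lewis-acid cleavage of the aryl methyl ethers: the acylium ion attacks the position para to one methoxy and ortho to the other (next to the chain), the site at which orcinol-type dimethyl ethers are acylated, and BBr3 then cleaves both ethers, the ortho one first by chelation to the ketone, while the saturated chain and the ketone are inert; no stereocentre.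

Step 3
Reactants: 7 1-(2,4-dihydroxy-6-pentadecylphenyl)ethan-1-one
Product: 8 2,4-dihydroxy-6-pentadecylphenyl acetate
Conditions: mCPBA (1.2 equiv), CH2Cl2, 0 °C → rt, dark; aq. Na2S2O3, pH 7 buffer wash, rapid chromatography
Reagents that add atoms: mCPBA (3-chloroperoxybenzoic acid), OOC(=O)c1cccc(Cl)c1
Why: Baeyer–Villiger oxidation: the peracid adds to the ketone, which is twisted by its two ortho substituents and activated by the internal hydrogen bond, and the very electron-rich 2,4-dihydroxy-6-alkylphenyl group migrates in preference to methyl, so the acetate lands only on the oxygen between chain and hydroxyl without having to tell three phenols apart; no stereocentre.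

**Compound list**
1 | 3,5-dimethoxybenzaldehyde | COc1cc(OC)cc(C=O)c1 | starting material
2 | hydrazine monohydrate | NN.O | starting material
3 | 1-bromotetradecane | CCCCCCCCCCCCCCBr | starting material
4 | (E)-(3,5-dimethoxybenzylidene)hydrazine | COc1cc(OC)cc(/C=N/N)c1 | intermediate
5 | 1,3-dimethoxy-5-pentadecylbenzene | CCCCCCCCCCCCCCCc1cc(OC)cc(OC)c1 | intermediate
6 | 1-(2,4-dimethoxy-6-pentadecylphenyl)ethan-1-one | CCCCCCCCCCCCCCCc1cc(OC)cc(OC)c1C(C)=O | intermediate
7 | 1-(2,4-dihydroxy-6-pentadecylphenyl)ethan-1-one | CCCCCCCCCCCCCCCc1cc(O)cc(O)c1C(C)=O | intermediate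
8 | 2,4-dihydroxy-6-pentadecylphenyl acetate | CCCCCCCCCCCCCCCc1cc(O)cc(O)c1OC(C)=O | target

**Step count and risks**
Total steps: 3. Longest linear sequence: 3 (1 → 5 → 7 → 8).

Most likely to fail, in this order:

Step 1 (hydrazone alkylation). The hydrazone may be N-alkylated by the bromide, reduced to 3,5-dimethoxytoluene or dimerised to the azine, and the alkylnickel species may lose tetradecene by β-hydride elimination. The fallback sets out from 1 and comes back at 5, still using the aldehyde carbon as a nucleophile but as a stoichiometric acyl anion. Aldehyde 1 is condensed with propane-1,3-dithiol (BF3·OEt2, CH2Cl2, 0 °C → rt) to give 2-(3,5-dimethoxyphenyl)-1,3-dithiane F1. This is lithiated (nBuLi, THF, −30 °C) and alkylated with bromide 3 to give 2-(3,5-dimethoxyphenyl)-2-tetradecyl-1,3-dithiane F2. Reductive desulfurisation with nickel boride made in the flask (NiCl2·6H2O, NaBH4, MeOH/THF, 0 °C → rt) then gives 5.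

Step 3 (Baeyer–Villiger oxidation with free phenols). The hydrogen-bonded ketone may react slowly, the electron-rich ring may be hydroxylated by the peracid, and the acetyl group may migrate to the neighbouring hydroxyl on work-up. The fallback sets out from 7 and comes back at 8, masking the phenols during the oxidation. Ketone 7 is silylated (TBSOTf, 2,6-lutidine, CH2Cl2, 0 °C) to 1-[2,4-bis(tert-butyldimethylsilyloxy)-6-pentadecylphenyl]ethan-1-one F5. This is oxidised (mCPBA, NaHCO3, CH2Cl2, rt) to 2,4-bis(tert-butyldimethylsilyloxy)-6-pentadecylphenyl acetate F6. Both silyl ethers are then removed under acidic fluoride conditions (HF·pyridine, THF/pyridine, 0 °C), which do not move or cleave the acetate, to give 8.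

Step 2 (one-flask acylation and demethylation). Some acylation may occur between the two methoxy groups, the para ether may cleave incompletely, and the crowded ketone may be lost by deacylation in the strongly acidic mixture. The fallback sets out from 5 and comes back at 7, reversing the order and acylating with a nitrile. Ether 5 is demethylated alone (BBr3, CH2Cl2, −78 °C → rt) to 5-pentadecylbenzene-1,3-diol F3. A Houben–Hoesch reaction with acetonitrile (ZnCl2, HCl gas, Et2O, 0 °C) then gives 1-(2,4-dihydroxy-6-pentadecylphenyl)ethan-1-iminium chloride F4, which is hydrolysed in water at 90 °C to 7.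

Further compounds
F1 | step 1 | 2-(3,5-dimethoxyphenyl)-1,3-dithiane | COc1cc(OC)cc(c1)C1SCCCS1
F2 | step 1 | 2-(3,5-dimethoxyphenyl)-2-tetradecyl-1,3-dithiane | CCCCCCCCCCCCCCC1(SCCCS1)c1cc(OC)cc(OC)c1
F3 | step 2 | 5-pentadecylbenzene-1,3-diol | CCCCCCCCCCCCCCCc1cc(O)cc(O)c1
F4 | step 2 | 1-(2,4-dihydroxy-6-pentadecylphenyl)ethan-1-iminium chloride | CCCCCCCCCCCCCCCc1cc(O)cc(O)c1C(C)=[NH2+].[Cl-]
F5 | step 3 | 1-[2,4-bis(tert-butyldimethylsilyloxy)-6-pentadecylphenyl]ethan-1-one | CCCCCCCCCCCCCCCc1cc(O[Si](C)(C)C(C)(C)C)cc(O[Si](C)(C)C(C)(C)C)c1C(C)=O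
F6 | step 3 | 2,4-bis(tert-butyldimethylsilyloxy)-6-pentadecylphenyl acetate | CCCCCCCCCCCCCCCc1cc(O[Si](C)(C)C(C)(C)C)cc(O[Si](C)(C)C(C)(C)C)c1OC(C)=O
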